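**Target:** (2R,3R)-2-(2,5-dihydroxy-4-methoxyphenyl)-3,5,7-trimethoxychroman-4-one (2,3-trans; C2 R, C3 R from the given SMILES).

**Retrosynthetic overview**
1. Target 22 ⇐ bis-benzyl ether 21 by neutral hydrogenolysis (last step).
2. Ring C (O1–C2 bond, the only ring made, closed last) ⇐ intramolecular Mitsunobu etherification of hydroxy ketone 19 with inversion at the benzylic carbon.
3. C4–C4a bond ⇐ Weinreb amide 12 + ortho-lithiated MOM ether of 3,5-dimethoxyphenol (ring A bought intact).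
4. C2–C3 bond (key bond, sets both stereocentres) ⇐ intermolecular Evans syn glycolate aldol of (R)-4-benzyl-3-(2-methoxyacetyl)oxazolidin-2-one 7 with aldehyde 4.
5. Aldehyde 4 (ring B) ⇐ methoxyhydroquinone 1 by O-benzylation and Vilsmeier–Haack formylation.

Assumption: O- or N-metalated forms of a numbered compound that are only protonated on work-up are not numbered separately; chromanone numbering is O1, C2 (aryl), C3 (OMe), C4 (C=O).

**Step 1**
Reactants: 1 2-methoxybenzene-1,4-diol (methoxyhydroquinone)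
Product: 2 1,4-bis(benzyloxy)-2-methoxybenzene
Conditions: BnBr (2.4 equiv), K2CO3, DMF, 60 °C, N2
Reagents that add atoms: benzyl bromide, BrCc1ccccc1
Why: Williamson etherification of both phenols with an SN2-reactive benzylic halide; no stereocentre is involved.

**Step 2**
Reactants: 2 1,4-bis(benzyloxy)-2-methoxybenzene
Product: 4 2,5-bis(benzyloxy)-4-methoxybenzaldehyde, via aryl iminium salt 3 (not isolated)
Conditions: POCl3, DMF, 0 → 70 °C; then aq. NaOAc, rt
Reagents that add atoms: N,N-dimethylformamide, CN(C)C=O; water, O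
Why: Vilsmeier–Haack formylation attacks the one ring position that is para to one alkoxy group (OMe) and ortho to another (OBn), the usual outcome for 1,2,4-trialkoxybenzenes, and the iminium salt is hydrolysed on work-up.

**Step 3**
Reactants: 5 (R)-4-benzyloxazolidin-2-one; 6 methoxyacetyl chloride
Product: 7 (R)-4-benzyl-3-(2-methoxyacetyl)oxazolidin-2-one
Conditions: n-BuLi, THF, −78 °C; then 6, −78 → 0 °C
Reagents that add atoms: none
Why: N-acylation of the lithiated oxazolidinone by an acid chloride (Evans auxiliary loading); the auxiliary stereocentre is untouched.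

**Step 4**
Reactants: 7 (R)-4-benzyl-3-(2-methoxyacetyl)oxazolidin-2-one; 4 2,5-bis(benzyloxy)-4-methoxybenzaldehyde
Product: 10 (R)-4-benzyl-3-[(2R,3S)-3-[2,5-bis(benzyloxy)-4-methoxyphenyl]-3-hydroxy-2-methoxypropanoyl]oxazolidin-2-one, via Z-boron enolate 8 (not isolated), via boron aldolate 9 (not isolated)
Conditions: Bu2BOTf, Et3N, CH2Cl2, −78 → 0 °C; then 4, −78 → 0 °C; then pH 7 buffer (KH2PO4/Na2HPO4), MeOH, 30% H2O2, 0 °C
Reagents that add atoms: none
Why: Evans syn glycolate aldol through a closed Zimmerman–Traxler chair of the Z-boron enolate, with the (R)-benzyl group shielding one enolate face, gives the 2,3-syn (2R,3S) adduct (expected >20:1); its C-2 (R) becomes C3 of the target and its C-3 (S) carbinol is placed for later inversion.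

**Step 5**
Reactants: 10 (R)-4-benzyl-3-[(2R,3S)-3-[2,5-bis(benzyloxy)-4-methoxyphenyl]-3-hydroxy-2-methoxypropanoyl]oxazolidin-2-one
Product: 11 (2R,3S)-3-[2,5-bis(benzyloxy)-4-methoxyphenyl]-3-hydroxy-N,2-dimethoxy-N-methylpropanamide
Conditions: AlMe3, MeONHMe·HCl, CH2Cl2, −10 → 0 °C; then aq. KNaC4H4O6
Reagents that add atoms: N,O-dimethylhydroxylamine hydrochloride, CNOC.Cl
Why: Weinreb transamination by the aluminium amide, directed to the exocyclic carbonyl by the free β-alkoxide, cleaves the auxiliary (recovered) without epimerising either centre.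

**Step 6**
Reactants: 11 (2R,3S)-3-[2,5-bis(benzyloxy)-4-methoxyphenyl]-3-hydroxy-N,2-dimethoxy-N-methylpropanamide
Product: 12 (2R,3S)-3-[2,5-bis(benzyloxy)-4-methoxyphenyl]-3-[(tert-butyldimethylsilyl)oxy]-N,2-dimethoxy-N-methylpropanamide
Conditions: TBSOTf, 2,6-lutidine, CH2Cl2, −78 → 0 °C
Reagents that add atoms: tert-butyldimethylsilyl triflate, CC(C)(C)[Si](C)(C)OS(=O)(=O)C(F)(F)F
Why: O-silylation of the secondary alcohol under non-nucleophilic base masks the carbinol against retro-aldol and alkoxide chemistry in the organolithium step, with configuration retained.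

**Step 7**
Reactants: 13 3,5-dimethoxyphenol
Product: 14 1,3-dimethoxy-5-(methoxymethoxy)benzene
Conditions: NaH, MOMCl, DMF, 0 °C → rt
Reagents that add atoms: chloromethyl methyl ether, COCCl
Why: O-alkylation of the phenolate (Williamson type) installs an acetal that both protects the phenol and directs ortho-lithiation.

**Step 8**
Reactants: 14 1,3-dimethoxy-5-(methoxymethoxy)benzene (1.5 equiv); 12 (2R,3S)-3-[2,5-bis(benzyloxy)-4-methoxyphenyl]-3-[(tert-butyldimethylsilyl)oxy]-N,2-dimethoxy-N-methylpropanamide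
Product: 17 (2R,3S)-3-[2,5-bis(benzyloxy)-4-methoxyphenyl]-3-[(tert-butyldimethylsilyl)oxy]-1-[2,4-dimethoxy-6-(methoxymethoxy)phenyl]-2-methoxypropan-1-one, via aryllithium 15 (not isolated), via tetrahedral adduct 16 (not isolated)
Conditions: n-BuLi, THF, 0 °C → rt; then 12, −78 → −20 °C; then aq. NH4Cl
Reagents that add atoms: none
Why: Directed ortho-metalation (OMOM outranks OMe, so lithiation goes to the position flanked by OMOM and OMe, two equivalent sites) followed by Weinreb ketone synthesis, in which the chelated tetrahedral adduct stops at the ketone stage and shields the α-stereocentre until quench.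

**Step 9**
Reactants: 17 (2R,3S)-3-[2,5-bis(benzyloxy)-4-methoxyphenyl]-3-[(tert-butyldimethylsilyl)oxy]-1-[2,4-dimethoxy-6-(methoxymethoxy)phenyl]-2-methoxypropan-1-one
Product: 18 (2R,3S)-3-[2,5-bis(benzyloxy)-4-methoxyphenyl]-3-[(tert-butyldimethylsilyl)oxy]-1-(2-hydroxy-4,6-dimethoxyphenyl)-2-methoxypropan-1-one
Conditions: MgBr2·OEt2, Et2O/toluene, 0 °C → rt; then H2O
Reagents that add atoms: none
Why: Chelation-assisted Lewis-acid acetal cleavage, in which MgBr2 bound between the ketone oxygen and the ortho acetal oxygen activates only this MOM group toward bromide, is aprotic and so should spare the silyl ether, the benzyl ethers and the ionisable benzylic C–O bond.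

**Step 10**
Reactants: 18 (2R,3S)-3-[2,5-bis(benzyloxy)-4-methoxyphenyl]-3-[(tert-butyldimethylsilyl)oxy]-1-(2-hydroxy-4,6-dimethoxyphenyl)-2-methoxypropan-1-one
Product: 19 (2R,3S)-3-[2,5-bis(benzyloxy)-4-methoxyphenyl]-3-hydroxy-1-(2-hydroxy-4,6-dimethoxyphenyl)-2-methoxypropan-1-one
Conditions: HF·pyridine, pyridine, THF, 0 °C → rt
Reagents that add atoms: none
Why: Fluoride-mediated desilylation under buffered, weakly acidic conditions avoids the base that would trigger retro-aldol or β-elimination of the β-hydroxy ketone.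

**Step 11**
Reactants: 19 (2R,3S)-3-[2,5-bis(benzyloxy)-4-methoxyphenyl]-3-hydroxy-1-(2-hydroxy-4,6-dimethoxyphenyl)-2-methoxypropan-1-one
Product: 21 (2R,3R)-2-[2,5-bis(benzyloxy)-4-methoxyphenyl]-3,5,7-trimethoxychroman-4-one, via alkoxyphosphonium phenolate 20 (not isolated)
Conditions: PPh3, DIAD (slow addition), THF, 0 °C → rt
Reagents that add atoms: none
Why: Intramolecular Mitsunobu etherification, in which the phenolate displaces the benzylic oxyphosphonium in a 6-exo-tet SN2 with inversion, turns the syn (2R,3S) aldol into the 2,3-trans (2R,3R) chromanone, which is also the thermodynamically preferred diastereomer.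

**Step 12**
Reactants: 21 (2R,3R)-2-[2,5-bis(benzyloxy)-4-methoxyphenyl]-3,5,7-trimethoxychroman-4-one
Product: 22 (2R,3R)-2-(2,5-dihydroxy-4-methoxyphenyl)-3,5,7-trimethoxychroman-4-one
Conditions: H2 (1 atm), Pd/C (10%), EtOAc, rt; filtration and concentration under argon
Reagents that add atoms: none
Why: Catalytic hydrogenolysis of the two aryl benzyl ethers under neutral conditions leaves the methyl ethers, the ketone and both stereocentres alone, and the reducing medium protects the air-sensitive hydroquinone.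

**Compound list**
1 | 2-methoxybenzene-1,4-diol (methoxyhydroquinone) | COc1cc(O)ccc1O | starting material
2 | 1,4-bis(benzyloxy)-2-methoxybenzene | COc1cc(OCc2ccccc2)ccc1OCc1ccccc1 | intermediate
3 | N-[2,5-bis(benzyloxy)-4-methoxybenzylidene]-N-methylmethanaminium dichlorophosphate | C[N+](C)=Cc1cc(OCc2ccccc2)c(OC)cc1OCc1ccccc1.[O-]P(=O)(Cl)Cl | intermediate (not isolated)
4 | 2,5-bis(benzyloxy)-4-methoxybenzaldehyde | O=Cc1cc(OCc2ccccc2)c(OC)cc1OCc1ccccc1 | intermediate
5 | (R)-4-benzyloxazolidin-2-one | O=C1OC[C@@H](Cc2ccccc2)N1 | starting material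
6 | methoxyacetyl chloride | COCC(=O)Cl | starting material
7 | (R)-4-benzyl-3-(2-methoxyacetyl)oxazolidin-2-one | COCC(=O)N1C(=O)OC[C@H]1Cc1ccccc1 | intermediate
8 | (R)-4-benzyl-3-[(Z)-1-[(dibutylboranyl)oxy]-2-methoxyethenyl]oxazolidin-2-one | CO/C=C(\OB(CCCC)CCCC)N1C(=O)OC[C@H]1Cc1ccccc1 | intermediate (not isolated)
9 | dibutylboron aldolate of 10 (O-BBu2 on C-3 of the (2R,3S)-propanoyl chain) | O=C(N1C(=O)OC[C@H]1Cc1ccccc1)[C@H](OC)[C@@H](OB(CCCC)CCCC)c1cc(OCc2ccccc2)c(OC)cc1OCc1ccccc1 | intermediate (not isolated)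
10 | (R)-4-benzyl-3-[(2R,3S)-3-[2,5-bis(benzyloxy)-4-methoxyphenyl]-3-hydroxy-2-methoxypropanoyl]oxazolidin-2-one | O=C(N1C(=O)OC[C@H]1Cc1ccccc1)[C@H](OC)[C@@H](O)c1cc(OCc2ccccc2)c(OC)cc1OCc1ccccc1 | intermediate
11 | (2R,3S)-3-[2,5-bis(benzyloxy)-4-methoxyphenyl]-3-hydroxy-N,2-dimethoxy-N-methylpropanamide | CON(C)C(=O)[C@H](OC)[C@@H](O)c1cc(OCc2ccccc2)c(OC)cc1OCc1ccccc1 | intermediate
12 | (2R,3S)-3-[2,5-bis(benzyloxy)-4-methoxyphenyl]-3-[(tert-butyldimethylsilyl)oxy]-N,2-dimethoxy-N-methylpropanamide | CON(C)C(=O)[C@H](OC)[C@@H](O[Si](C)(C)C(C)(C)C)c1cc(OCc2ccccc2)c(OC)cc1OCc1ccccc1 | intermediate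
13 | 3,5-dimethoxyphenol | COc1cc(O)cc(OC)c1 | starting material
14 | 1,3-dimethoxy-5-(methoxymethoxy)benzene | COCOc1cc(OC)cc(OC)c1 | intermediate
15 | [2,4-dimethoxy-6-(methoxymethoxy)phenyl]lithium | [Li]c1c(OC)cc(OC)cc1OCOC | intermediate (not isolated)
16 | lithium (2R,3S)-3-[2,5-bis(benzyloxy)-4-methoxyphenyl]-3-[(tert-butyldimethylsilyl)oxy]-1-[2,4-dimethoxy-6-(methoxymethoxy)phenyl]-2-methoxy-1-[methoxy(methyl)amino]propan-1-olate (C-1 undefined) | [Li]OC(N(C)OC)(c1c(OC)cc(OC)cc1OCOC)[C@H](OC)[C@@H](O[Si](C)(C)C(C)(C)C)c1cc(OCc2ccccc2)c(OC)cc1OCc1ccccc1 | intermediate (not isolated)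
17 | (2R,3S)-3-[2,5-bis(benzyloxy)-4-methoxyphenyl]-3-[(tert-butyldimethylsilyl)oxy]-1-[2,4-dimethoxy-6-(methoxymethoxy)phenyl]-2-methoxypropan-1-one | COCOc1cc(OC)cc(OC)c1C(=O)[C@H](OC)[C@@H](O[Si](C)(C)C(C)(C)C)c1cc(OCc2ccccc2)c(OC)cc1OCc1ccccc1 | intermediate
18 | (2R,3S)-3-[2,5-bis(benzyloxy)-4-methoxyphenyl]-3-[(tert-butyldimethylsilyl)oxy]-1-(2-hydroxy-4,6-dimethoxyphenyl)-2-methoxypropan-1-one | COc1cc(O)c(C(=O)[C@H](OC)[C@@H](O[Si](C)(C)C(C)(C)C)c2cc(OCc3ccccc3)c(OC)cc2OCc2ccccc2)c(OC)c1 | intermediate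
19 | (2R,3S)-3-[2,5-bis(benzyloxy)-4-methoxyphenyl]-3-hydroxy-1-(2-hydroxy-4,6-dimethoxyphenyl)-2-methoxypropan-1-one | COc1cc(O)c(C(=O)[C@H](OC)[C@@H](O)c2cc(OCc3ccccc3)c(OC)cc2OCc2ccccc2)c(OC)c1 | intermediate
20 | O-triphenylphosphonium derivative of the benzylic alcohol of 19 with the ring A phenol as phenolate (zwitterion; C-2 and C-3 as in 19) | COc1cc([O-])c(C(=O)[C@H](OC)[C@@H](O[P+](c2ccccc2)(c2ccccc2)c2ccccc2)c2cc(OCc3ccccc3)c(OC)cc2OCc2ccccc2)c(OC)c1 | intermediate (not isolated)
21 | (2R,3R)-2-[2,5-bis(benzyloxy)-4-methoxyphenyl]-3,5,7-trimethoxychroman-4-one (2,3-trans) | COc1cc(OC)c2c(c1)O[C@H](c1cc(OCc3ccccc3)c(OC)cc1OCc1ccccc1)[C@@H](OC)C2=O | intermediate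
22 | (2R,3R)-2-(2,5-dihydroxy-4-methoxyphenyl)-3,5,7-trimethoxychroman-4-one (2,3-trans) | COc1cc(OC)c2c(c1)O[C@H](c1cc(O)c(OC)cc1O)[C@@H](OC)C2=O | target

**Totals**
Total step count: 12. Longest linear sequence: 10 steps (1 → 2 → 4 → 10 → 11 → 12 → 17 → 18 → 19 → 21 → 22; steps 1, 2, 4, 5, 6, 8, 9, 10, 11, 12).

**Three steps most likely to fail**

Step 8 (aryllithium acylation). The di-ortho-substituted aryllithium may add slowly to the branched Weinreb amide and enolise it instead, and any lithiation between the two methoxy groups would give an isomeric ketone to be separated. The fallback sets out from 12 and comes back to the route at 17. Reduction of 12 with i-Bu2AlH (THF, −78 °C) gives (2R,3S)-3-[2,5-bis(benzyloxy)-4-methoxyphenyl]-3-[(tert-butyldimethylsilyl)oxy]-2-methoxypropanal F1. Aryllithium 15 adds to this far more electrophilic aldehyde at −78 °C to give (1RS,2S,3S)-3-[2,5-bis(benzyloxy)-4-methoxyphenyl]-3-[(tert-butyldimethylsilyl)oxy]-1-[2,4-dimethoxy-6-(methoxymethoxy)phenyl]-2-methoxypropan-1-ol F2 (both carbinol epimers; the two existing centres are unchanged in space, the C-2 descriptor changes only through the sequence rule). Dess–Martin periodinane with NaHCO3 in CH2Cl2 oxidises both epimers to 17.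

Step 9 (MOM removal on the advanced ketone). The cleavage may be sluggish, or the Lewis acid may touch the silyl ether or the electron-rich benzylic C–O bond. The fallback sets out from 14 and comes back to the route at 18, moving the acid step to a simple arene and using a palladium-labile group late. Lithiation of 14 as in step 8 and quenching 15 with I2 gives 2-iodo-1,5-dimethoxy-3-(methoxymethoxy)benzene F3, which can be purified free of any regioisomer. HCl in MeOH at 50 °C cleaves the acetal to 2-iodo-3,5-dimethoxyphenol F4. Allyl bromide and K2CO3 in acetone give 1-(allyloxy)-2-iodo-3,5-dimethoxybenzene F5. Iodine–lithium exchange (n-BuLi, THF, −78 °C) gives [2-(allyloxy)-4,6-dimethoxyphenyl]lithium F6, which is kept cold and added to 12 to give (2R,3S)-1-[2-(allyloxy)-4,6-dimethoxyphenyl]-3-[2,5-bis(benzyloxy)-4-methoxyphenyl]-3-[(tert-butyldimethylsilyl)oxy]-2-methoxypropan-1-one F7. Pd(PPh3)4 and morpholine in THF at rt remove the allyl group under neutral conditions and deliver 18.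

Step 11 (Mitsunobu ring closure). E1cB dehydration of the β-hydroxy ketone to the 2'-hydroxy-α-methoxychalcone can compete, and partial ionisation of the very electron-rich benzylic centre could give some 2,3-cis isomer. The fallback sets out from 19 and comes back to the route at 21 with no new isolated compound (F0). Compound 19 is stirred with catalytic camphorsulfonic acid and 4 Å molecular sieves in CH2Cl2 at 0 °C. The benzylic hydroxyl ionises to a cation stabilised by the ortho and para oxygens, and the ring A phenol traps it under thermodynamic control to give the diequatorial 2,3-trans chromanone, with C3 untouched. The ee of 21 must be checked by chiral HPLC, because E1 loss of H-3 followed by oxa-Michael re-closure would racemise.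

**Further compounds**
F1 | step 8 | (2R,3S)-3-[2,5-bis(benzyloxy)-4-methoxyphenyl]-3-[(tert-butyldimethylsilyl)oxy]-2-methoxypropanal | O=C[C@H](OC)[C@@H](O[Si](C)(C)C(C)(C)C)c1cc(OCc2ccccc2)c(OC)cc1OCc1ccccc1
F2 | step 8 | (1RS,2S,3S)-3-[2,5-bis(benzyloxy)-4-methoxyphenyl]-3-[(tert-butyldimethylsilyl)oxy]-1-[2,4-dimethoxy-6-(methoxymethoxy)phenyl]-2-methoxypropan-1-ol | COCOc1cc(OC)cc(OC)c1C(O)[C@H](OC)[C@@H](O[Si](C)(C)C(C)(C)C)c1cc(OCc2ccccc2)c(OC)cc1OCc1ccccc1
F3 | step 9 | 2-iodo-1,5-dimethoxy-3-(methoxymethoxy)benzene | COCOc1cc(OC)cc(OC)c1I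
F4 | step 9 | 2-iodo-3,5-dimethoxyphenol | COc1cc(O)c(I)c(OC)c1
F5 | step 9 | 1-(allyloxy)-2-iodo-3,5-dimethoxybenzene | C=CCOc1cc(OC)cc(OC)c1I
F6 | step 9 | [2-(allyloxy)-4,6-dimethoxyphenyl]lithium | [Li]c1c(OC)cc(OC)cc1OCC=C
F7 | step 9 | (2R,3S)-1-[2-(allyloxy)-4,6-dimethoxyphenyl]-3-[2,5-bis(benzyloxy)-4-methoxyphenyl]-3-[(tert-butyldimethylsilyl)oxy]-2-methoxypropan-1-one | C=CCOc1cc(OC)cc(OC)c1C(=O)[C@H](OC)[C@@H](O[Si](C)(C)C(C)(C)C)c1cc(OCc2ccccc2)c(OC)cc1OCc1ccccc1
F0 | step 11 | none | none
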